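## Retrosynthetic overview

1. The 28-membered lactone-lactam is the only ring of the target. It is opened at the C4=C5 enoate and closed last by an intramolecular Horner–Wadsworth–Emmons reaction; the ester (O2–C3) and amide (N27–C28) are made intermolecularly. Numbering: C1 = propyl-bearing ring carbon, O2, C3 = ester C=O, C4–C26 along the chain, N27, C28 = amide C=O.
2. The open chain is cut at C19–C20: B-alkyl Suzuki–Miyaura coupling of a western 2-bromo-1,3-diene (C5–C19) with an eastern terminal alkene (C20–C28 plus C1–C4).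
3. Western fragment: the C14–C15 bond and the C15 ethyl stereocentre come from a Johnson–Claisen [3,3]-sigmatropic rearrangement with 1,3-chirality transfer from (S)-but-3-yn-2-ol. C6 is bought as the Roche-ester-derived bromide, and the C18=C19 geometry comes from a bromo-HWE olefination.
4. Eastern fragment: C22, C23 and C25 are C2, C3 and C5 of D-mannose (methylenation at C1, deoxygenation at C4, amination at C6); C1 is bought as L-norvaline.
5. Ring order: the two dioxolanes bought with diacetone-D-mannose are protecting groups only (removed in steps 18 and 26); the macrocycle is closed once, in step 25.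

Assumption: the α-bromophosphonate and every compound carrying the CH(CH3)P(O)(OEt)2 unit are used as mixtures at that carbon, which becomes sp2 in the olefinations; 9-BBN and the Grignard reagent are bought as THF solutions.

## Route

Step 1
Reactants: 1 (S)-but-3-yn-2-ol
Product: 2 (S)-hex-3-yn-2-ol
Conditions: n-BuLi (2.1 equiv), THF, −78 → 0 °C; EtI, DMPU, −78 °C → rt
Reagents that add atoms: iodoethane (CCI)
Why: Alkylation of the alkoxide/acetylide dianion takes place at the acetylide carbon only, so the bought carbinol stereocentre is untouched.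

Step 2
Reactants: 2 (S)-hex-3-yn-2-ol
Product: 3 (2S,3Z)-hex-3-en-2-ol
Conditions: H2 (1 atm), Pd/CaCO3–Pb(OAc)2 (Lindlar), quinoline, pentane, rt
Reagents that add atoms: none
Why: Lindlar semihydrogenation adds H2 syn and stops at the (Z)-allylic alcohol.

Step 3
Reactants: 3 (2S,3Z)-hex-3-en-2-ol
Product: 5 ethyl (3R,4E)-3-ethylhex-4-enoate, via ketene acetal 4 (not isolated)
Conditions: MeC(OEt)3 (6 equiv), EtCO2H (cat.), 140 °C, EtOH distilled off
Reagents that add atoms: triethyl orthoacetate (CCOC(C)(OCC)OCC)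
Why: Johnson–Claisen [3,3]-sigmatropic rearrangement through a chair transition state with the carbinol methyl equatorial forms the C14–C15 bond suprafacially, so the (S)-carbinol of the (Z)-alkene is relayed to (R)-C15 and the new alkene is (E).

Step 4
Reactants: 5 ethyl (3R,4E)-3-ethylhex-4-enoate
Product: 6 (3R,4E)-3-ethylhex-4-en-1-ol
Conditions: LiAlH4, Et2O, 0 °C
Reagents that add atoms: none
Why: Hydride reduction of the ester to the primary alcohol does not touch the allylic stereocentre or the alkene.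

Step 5
Reactants: 6 (3R,4E)-3-ethylhex-4-en-1-ol
Product: 7 (2E,4R)-6-bromo-4-ethylhex-2-ene
Conditions: CBr4, PPh3, CH2Cl2, 0 °C
Reagents that add atoms: tetrabromomethane (BrC(Br)(Br)Br)
Why: Appel bromination converts the primary alcohol into the bromide under neutral conditions.

Step 6
Reactants: 8 (S)-3-bromo-2-methylpropan-1-ol
Product: 9 [(2S)-3-bromo-2-methylpropoxy]triethylsilane
Conditions: TESCl, imidazole, CH2Cl2, 0 °C
Reagents that add atoms: chlorotriethylsilane (CC[Si](Cl)(CC)CC)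
Why: Silylation of the primary alcohol gives a TES ether that can later be oxidised directly to the aldehyde.

Step 7
Reactants: 9 [(2S)-3-bromo-2-methylpropoxy]triethylsilane, 10 pent-4-en-1-ylmagnesium bromide
Product: 11 triethyl{[(2R)-2-methyloct-7-en-1-yl]oxy}silane
Conditions: Li2CuCl4 (3 mol%), THF/NMP, 0 °C → rt
Reagents that add atoms: none
Why: Kochi-type copper-catalysed sp3–sp3 Grignard cross-coupling at the primary bromide does not involve the methyl stereocentre (the descriptor changes only through CIP priorities).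

Step 8
Reactants: 11 triethyl{[(2R)-2-methyloct-7-en-1-yl]oxy}silane, 7 (2E,4R)-6-bromo-4-ethylhex-2-ene
Product: 13 triethyl{[(2R,11R,12E)-11-ethyl-2-methyltetradec-12-en-1-yl]oxy}silane, via alkylborane 12 (not isolated)
Conditions: 9-BBN, THF, rt; then 7, Pd(OAc)2 (4 mol%), PCy3 (8 mol%), K3PO4·H2O, THF, rt
Reagents that add atoms: none
Why: Anti-Markovnikov hydroboration followed by Fu-type alkyl–alkyl Suzuki–Miyaura coupling (the bulky PCy3 suppresses β-hydride elimination) joins C12 to C13.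

Step 9
Reactants: 13 triethyl{[(2R,11R,12E)-11-ethyl-2-methyltetradec-12-en-1-yl]oxy}silane
Product: 14 (2E,4R,13R)-4-ethyl-13-methyl-14-[(triethylsilyl)oxy]tetradec-2-enal
Conditions: crotonaldehyde (5 equiv), second-generation Hoveyda–Grubbs catalyst RuCl2(H2IMes)(=CH-C6H4-2-OiPr) (5 mol%), CH2Cl2, 40 °C
Reagents that add atoms: (E)-but-2-enal (C/C=C/C=O)
Why: Olefin cross-metathesis exchanges the propenyl terminus for the conjugated aldehyde with thermodynamic (E)-selectivity and expels volatile but-2-ene.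

Step 10
Reactants: 15 methyl 2-[bis(2,2,2-trifluoroethoxy)phosphoryl]acetate
Product: 16 methyl 2-[bis(2,2,2-trifluoroethoxy)phosphoryl]-2-bromoacetate
Conditions: NaH, THF, 0 °C; inverse addition to Br2 (1.0 equiv), −78 °C
Reagents that add atoms: bromine (BrBr)
Why: Electrophilic α-bromination of the stabilised phosphonate carbanion; inverse addition limits dibromination.

Step 11
Reactants: 14 (2E,4R,13R)-4-ethyl-13-methyl-14-[(triethylsilyl)oxy]tetradec-2-enal, 16 methyl 2-[bis(2,2,2-trifluoroethoxy)phosphoryl]-2-bromoacetate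
Product: 17 methyl (2E,4E,6R,15R)-2-bromo-6-ethyl-15-methyl-16-[(triethylsilyl)oxy]hexadeca-2,4-dienoate
Conditions: 16, KOt-Bu, 18-crown-6, THF, −78 °C; then 14
Reagents that add atoms: none
Why: Horner–Wadsworth–Emmons olefination with the bis(trifluoroethyl) bromophosphonoacetate is under Still–Gennari-type kinetic control and places the ester cis to C17, giving the (2E)-α-bromo dienoate.

Step 12
Reactants: 17 methyl (2E,4E,6R,15R)-2-bromo-6-ethyl-15-methyl-16-[(triethylsilyl)oxy]hexadeca-2,4-dienoate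
Product: 18 (2E,4E,6R,15R)-2-bromo-6-ethyl-15-methyl-16-[(triethylsilyl)oxy]hexadeca-2,4-dien-1-ol
Conditions: i-Bu2AlH (2.3 equiv), CH2Cl2, −78 °C
Reagents that add atoms: none
Why: 1,2-Reduction of the enoate gives the allylic alcohol and leaves the vinyl bromide and the alkene geometry intact.

Step 13
Reactants: 18 (2E,4E,6R,15R)-2-bromo-6-ethyl-15-methyl-16-[(triethylsilyl)oxy]hexadeca-2,4-dien-1-ol
Product: 19 {[(2R,11R,12E,14E)-15-bromo-11-ethyl-16-methoxy-2-methylhexadeca-12,14-dien-1-yl]oxy}triethylsilane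
Conditions: NaH, MeI, THF, 0 °C → rt
Reagents that add atoms: iodomethane (CI)
Why: Williamson methylation of the allylic alkoxide; the vinylic H is cis to Br, so anti-elimination of HBr is not available.

Step 14
Reactants: 20 L-norvaline
Product: 21 (S)-2-hydroxypentanoic acid
Conditions: NaNO2, 1 M H2SO4, 0 °C → rt
Reagents that add atoms: water (O)
Why: Diazotisation proceeds with double inversion through the α-lactone, so the hydroxy acid is formed with net retention.

Step 15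
Reactants: 22 2,3:5,6-di-O-isopropylidene-α-D-mannofuranose
Product: 23 1,2-dideoxy-3,4:6,7-di-O-isopropylidene-D-manno-hept-1-enitol (free 5-OH)
Conditions: Ph3PCH3Br, KOt-Bu, THF, 0 °C → reflux
Reagents that add atoms: methyltriphenylphosphonium bromide (C[P+](c1ccccc1)(c1ccccc1)c1ccccc1.[Br-])
Why: Wittig methylenation of the open-chain aldehyde form of the lactol turns mannose C1 into C21 of the vinyl group and leaves C2, C3 and C5 (future C22, C23, C25) untouched.

Step 16
Reactants: 23 1,2-dideoxy-3,4:6,7-di-O-isopropylidene-D-manno-hept-1-enitol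
Product: 24 5-O-[(methylsulfanyl)carbonothioyl] derivative of 23 (S-methyl xanthate)
Conditions: NaH, imidazole (cat.), THF, 0 °C; CS2; MeI
Reagents that add atoms: carbon disulfide (S=C=S), iodomethane (CI)
Why: Xanthate formation activates the only free hydroxyl for radical deoxygenation.

Step 17
Reactants: 24 S-methyl xanthate of 23
Product: 25 (4S,5R)-4-{[(4S)-2,2-dimethyl-1,3-dioxolan-4-yl]methyl}-2,2-dimethyl-5-vinyl-1,3-dioxolane
Conditions: Bu3SnH, AIBN (cat.), toluene, 110 °C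
Reagents that add atoms: none
Why: Barton–McCombie radical deoxygenation removes the oxygen at C24; the neighbouring stereocentres are not involved, and cyclisation of the radical onto the vinyl group would be a disfavoured 5-endo or 4-exo closure.

Step 18
Reactants: 25 (4S,5R)-4-{[(4S)-2,2-dimethyl-1,3-dioxolan-4-yl]methyl}-2,2-dimethyl-5-vinyl-1,3-dioxolane
Product: 26 (2S)-3-[(4S,5R)-2,2-dimethyl-5-vinyl-1,3-dioxolan-4-yl]propane-1,2-diol
Conditions: AcOH/H2O (4:1), rt
Reagents that add atoms: none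
Why: Selective acetal hydrolysis, because the terminal monosubstituted dioxolane is cleaved faster than the internal cis-4,5-disubstituted one.

Step 19
Reactants: 26 (2S)-3-[(4S,5R)-2,2-dimethyl-5-vinyl-1,3-dioxolan-4-yl]propane-1,2-diol
Product: 28 (2S)-1-amino-3-[(4S,5R)-2,2-dimethyl-5-vinyl-1,3-dioxolan-4-yl]propan-2-ol, via primary tosylate 27 (not isolated)
Conditions: TsCl (1.05 equiv), Et3N, Bu2SnO (2 mol%), CH2Cl2, 0 °C; then NH3 (7 M in MeOH), 50 °C, sealed tube
Reagents that add atoms: ammonia (N)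
Why: Tin-catalysed selective primary tosylation followed by SN2 ammonolysis at C26 (directly or through the terminal epoxide) never breaks the C25–O bond, so C25 keeps its configuration.

Step 20
Reactants: 28 (2S)-1-amino-3-[(4S,5R)-2,2-dimethyl-5-vinyl-1,3-dioxolan-4-yl]propan-2-ol
Product: 29 (2S)-2-[(tert-butyldimethylsilyl)oxy]-3-[(4S,5R)-2,2-dimethyl-5-vinyl-1,3-dioxolan-4-yl]propan-1-amine
Conditions: TBSCl, imidazole, DMF, rt; aqueous work-up
Reagents that add atoms: tert-butyl(chloro)dimethylsilane (CC(C)(C)[Si](C)(C)Cl)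
Why: Chemoselective O-silylation, since any N-silyl amine formed is hydrolysed on work-up.

Step 21
Reactants: 29 (2S)-2-[(tert-butyldimethylsilyl)oxy]-3-[(4S,5R)-2,2-dimethyl-5-vinyl-1,3-dioxolan-4-yl]propan-1-amine, 21 (S)-2-hydroxypentanoic acid
Product: 30 (2S)-N-{(2S)-2-[(tert-butyldimethylsilyl)oxy]-3-[(4S,5R)-2,2-dimethyl-5-vinyl-1,3-dioxolan-4-yl]propyl}-2-hydroxypentanamide
Conditions: DIC, HOBt, CH2Cl2, 0 °C → rt
Reagents that add atoms: none
Why: Carbodiimide/HOBt amide coupling, in which N-acylation of the primary amine outruns self-esterification of the hydroxy acid and the HOBt ester does not epimerise C1.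

Step 22
Reactants: 30 (2S)-N-{(2S)-2-[(tert-butyldimethylsilyl)oxy]-3-[(4S,5R)-2,2-dimethyl-5-vinyl-1,3-dioxolan-4-yl]propyl}-2-hydroxypentanamide, 31 2-(diethoxyphosphoryl)propanoic acid
Product: 32 (2S)-1-({(2S)-2-[(tert-butyldimethylsilyl)oxy]-3-[(4S,5R)-2,2-dimethyl-5-vinyl-1,3-dioxolan-4-yl]propyl}amino)-1-oxopentan-2-yl 2-(diethoxyphosphoryl)propanoate
Conditions: DIC, DMAP (cat.), CH2Cl2, 0 °C → rt
Reagents that add atoms: none
Why: Steglich esterification of the only free hydroxyl installs the phosphonopropionate needed for ring closure.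

Step 23
Reactants: 32 the phosphonate ester from step 22, 19 {[(2R,11R,12E,14E)-15-bromo-11-ethyl-16-methoxy-2-methylhexadeca-12,14-dien-1-yl]oxy}triethylsilane
Product: 34 (2S)-1-({(2S)-2-[(tert-butyldimethylsilyl)oxy]-3-[(4S,5R)-5-{(3Z,5E,7R,16R)-7-ethyl-3-(methoxymethyl)-16-methyl-17-[(triethylsilyl)oxy]heptadeca-3,5-dien-1-yl}-2,2-dimethyl-1,3-dioxolan-4-yl]propyl}amino)-1-oxopentan-2-yl 2-(diethoxyphosphoryl)propanoate, via alkylborane 33 (not isolated)
Conditions: 9-BBN (2.5 equiv), THF, rt; then 19, Pd(dppf)Cl2 (10 mol%), AsPh3, K3PO4 (3 M aq.), DMF, rt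
Reagents that add atoms: none
Why: B-alkyl Suzuki–Miyaura coupling of the primary alkylborane with the vinyl bromide proceeds with retention, so C20 ends up trans to C17 and the methoxymethyl group cis to it.

Step 24
Reactants: 34 the coupled TES ether from step 23
Product: 35 (2S)-1-({(2S)-2-[(tert-butyldimethylsilyl)oxy]-3-[(4S,5R)-5-[(3Z,5E,7R,16R)-7-ethyl-3-(methoxymethyl)-16-methyl-17-oxoheptadeca-3,5-dien-1-yl]-2,2-dimethyl-1,3-dioxolan-4-yl]propyl}amino)-1-oxopentan-2-yl 2-(diethoxyphosphoryl)propanoate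
Conditions: (COCl)2, DMSO, CH2Cl2, −78 °C; 34, −78 → −40 °C; Et3N, → 0 °C
Reagents that add atoms: none
Why: Under Swern conditions the primary TES ether is cleaved and oxidised to the aldehyde in one operation, while the secondary TBS ether and the acetonide survive.

Step 25
Reactants: 35 the aldehyde-phosphonate from step 24
Product: 36 protected macrocycle (target with the C22/C23 diol as acetonide and C25-OH as TBS ether)
Conditions: LiCl, i-Pr2NEt, MeCN/THF (0.001 M), rt
Reagents that add atoms: none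
Why: Masamune–Roush intramolecular Horner–Wadsworth–Emmons olefination at high dilution closes the 28-membered ring, gives the (E)-2-methyl enoate and is mild enough not to epimerise C6.

Step 26
Reactants: 36 protected macrocycle
Product: 37 CNP0215906.3 (target)
Conditions: TFA/THF/H2O (1:4:1), 0 °C → rt
Reagents that add atoms: none
Why: Aqueous acid hydrolyses the isopropylidene acetal and the TBS ether in one global deprotection that leaves the ester, amide and diene intact.

## Compound list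

1 | (S)-but-3-yn-2-ol | C[C@H](O)C#C | starting material
2 | (S)-hex-3-yn-2-ol | C[C@H](O)C#CCC | intermediate
3 | (2S,3Z)-hex-3-en-2-ol | C[C@H](O)/C=C\CC | intermediate
4 | 1-ethoxy-1-{[(2S,3Z)-hex-3-en-2-yl]oxy}ethene (mixed ketene acetal, not isolated) | C=C(OCC)O[C@@H](C)/C=C\CC | intermediate
5 | ethyl (3R,4E)-3-ethylhex-4-enoate | CCOC(=O)C[C@@H](CC)/C=C/C | intermediate
6 | (3R,4E)-3-ethylhex-4-en-1-ol | OCC[C@@H](CC)/C=C/C | intermediate
7 | (2E,4R)-6-bromo-4-ethylhex-2-ene | BrCC[C@@H](CC)/C=C/C | intermediate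
8 | (S)-3-bromo-2-methylpropan-1-ol | OC[C@H](C)CBr | starting material
9 | [(2S)-3-bromo-2-methylpropoxy]triethylsilane | CC[Si](CC)(CC)OC[C@H](C)CBr | intermediate
10 | pent-4-en-1-ylmagnesium bromide | C=CCCC[Mg]Br | starting material
11 | triethyl{[(2R)-2-methyloct-7-en-1-yl]oxy}silane | CC[Si](CC)(CC)OC[C@H](C)CCCCC=C | intermediate
12 | 9-{(7R)-7-methyl-8-[(triethylsilyl)oxy]octyl}-9-borabicyclo[3.3.1]nonane (not isolated) | CC[Si](CC)(CC)OC[C@H](C)CCCCCCB1C2CCCC1CCC2 | intermediate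
13 | triethyl{[(2R,11R,12E)-11-ethyl-2-methyltetradec-12-en-1-yl]oxy}silane | CC[Si](CC)(CC)OC[C@H](C)CCCCCCCC[C@@H](CC)/C=C/C | intermediate
14 | (2E,4R,13R)-4-ethyl-13-methyl-14-[(triethylsilyl)oxy]tetradec-2-enal | CC[Si](CC)(CC)OC[C@H](C)CCCCCCCC[C@@H](CC)/C=C/C=O | intermediate
15 | methyl 2-[bis(2,2,2-trifluoroethoxy)phosphoryl]acetate | COC(=O)CP(=O)(OCC(F)(F)F)OCC(F)(F)F | starting material
16 | methyl 2-[bis(2,2,2-trifluoroethoxy)phosphoryl]-2-bromoacetate (racemic) | COC(=O)C(Br)P(=O)(OCC(F)(F)F)OCC(F)(F)F | intermediate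
17 | methyl (2E,4E,6R,15R)-2-bromo-6-ethyl-15-methyl-16-[(triethylsilyl)oxy]hexadeca-2,4-dienoate | CC[Si](CC)(CC)OC[C@H](C)CCCCCCCC[C@@H](CC)/C=C/C=C(\C(=O)OC)Br | intermediate
18 | (2E,4E,6R,15R)-2-bromo-6-ethyl-15-methyl-16-[(triethylsilyl)oxy]hexadeca-2,4-dien-1-ol | CC[Si](CC)(CC)OC[C@H](C)CCCCCCCC[C@@H](CC)/C=C/C=C(\CO)Br | intermediate
19 | {[(2R,11R,12E,14E)-15-bromo-11-ethyl-16-methoxy-2-methylhexadeca-12,14-dien-1-yl]oxy}triethylsilane | CC[Si](CC)(CC)OC[C@H](C)CCCCCCCC[C@@H](CC)/C=C/C=C(\COC)Br | intermediate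
20 | L-norvaline, (S)-2-aminopentanoic acid | CCC[C@H](N)C(=O)O | starting material
21 | (S)-2-hydroxypentanoic acid | CCC[C@H](O)C(=O)O | intermediate
22 | 2,3:5,6-di-O-isopropylidene-α-D-mannofuranose | O[C@H]1O[C@H]([C@H]2COC(C)(C)O2)[C@@H]2OC(C)(C)O[C@H]12 | starting material
23 | 1,2-dideoxy-3,4:6,7-di-O-isopropylidene-D-manno-hept-1-enitol | C=C[C@H]1OC(C)(C)O[C@H]1[C@H](O)[C@H]1COC(C)(C)O1 | intermediate
24 | 5-O-[(methylsulfanyl)carbonothioyl] derivative of 23 | C=C[C@H]1OC(C)(C)O[C@H]1[C@H](OC(=S)SC)[C@H]1COC(C)(C)O1 | intermediate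
25 | (4S,5R)-4-{[(4S)-2,2-dimethyl-1,3-dioxolan-4-yl]methyl}-2,2-dimethyl-5-vinyl-1,3-dioxolane | C=C[C@H]1OC(C)(C)O[C@H]1C[C@H]1COC(C)(C)O1 | intermediate
26 | (2S)-3-[(4S,5R)-2,2-dimethyl-5-vinyl-1,3-dioxolan-4-yl]propane-1,2-diol | C=C[C@H]1OC(C)(C)O[C@H]1C[C@H](O)CO | intermediate
27 | (2S)-3-[(4S,5R)-2,2-dimethyl-5-vinyl-1,3-dioxolan-4-yl]-2-hydroxypropyl 4-methylbenzenesulfonate (not isolated) | C=C[C@H]1OC(C)(C)O[C@H]1C[C@H](O)COS(=O)(=O)c1ccc(C)cc1 | intermediate
28 | (2S)-1-amino-3-[(4S,5R)-2,2-dimethyl-5-vinyl-1,3-dioxolan-4-yl]propan-2-ol | C=C[C@H]1OC(C)(C)O[C@H]1C[C@H](O)CN | intermediate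
29 | (2S)-2-[(tert-butyldimethylsilyl)oxy]-3-[(4S,5R)-2,2-dimethyl-5-vinyl-1,3-dioxolan-4-yl]propan-1-amine | C=C[C@H]1OC(C)(C)O[C@H]1C[C@H](O[Si](C)(C)C(C)(C)C)CN | intermediate
30 | (2S)-N-{(2S)-2-[(tert-butyldimethylsilyl)oxy]-3-[(4S,5R)-2,2-dimethyl-5-vinyl-1,3-dioxolan-4-yl]propyl}-2-hydroxypentanamide | C=C[C@H]1OC(C)(C)O[C@H]1C[C@H](O[Si](C)(C)C(C)(C)C)CNC(=O)[C@@H](O)CCC | intermediate
31 | 2-(diethoxyphosphoryl)propanoic acid (racemic) | CCOP(=O)(OCC)C(C)C(=O)O | starting material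
32 | (2S)-1-({(2S)-2-[(tert-butyldimethylsilyl)oxy]-3-[(4S,5R)-2,2-dimethyl-5-vinyl-1,3-dioxolan-4-yl]propyl}amino)-1-oxopentan-2-yl 2-(diethoxyphosphoryl)propanoate | C=C[C@H]1OC(C)(C)O[C@H]1C[C@H](O[Si](C)(C)C(C)(C)C)CNC(=O)[C@@H](OC(=O)C(C)P(=O)(OCC)OCC)CCC | intermediate
33 | B-alkyl-9-BBN from hydroboration of the vinyl group of 32, boron on C20 (not isolated) | C1CCC2CCCC1B2CC[C@H]1OC(C)(C)O[C@H]1C[C@H](O[Si](C)(C)C(C)(C)C)CNC(=O)[C@@H](OC(=O)C(C)P(=O)(OCC)OCC)CCC | intermediate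
34 | coupled TES ether: 32 with its vinyl group replaced by the (3Z,5E,7R,16R)-7-ethyl-3-(methoxymethyl)-16-methyl-17-[(triethylsilyl)oxy]heptadeca-3,5-dien-1-yl chain | CC[Si](CC)(CC)OC[C@H](C)CCCCCCCC[C@@H](CC)/C=C/C=C(\COC)CC[C@H]1OC(C)(C)O[C@H]1C[C@H](O[Si](C)(C)C(C)(C)C)CNC(=O)[C@@H](OC(=O)C(C)P(=O)(OCC)OCC)CCC | intermediate
35 | aldehyde-phosphonate: 34 with CH2OTES oxidised to CHO (17-oxo chain, 16R) | O=C[C@H](C)CCCCCCCC[C@@H](CC)/C=C/C=C(\COC)CC[C@H]1OC(C)(C)O[C@H]1C[C@H](O[Si](C)(C)C(C)(C)C)CNC(=O)[C@@H](OC(=O)C(C)P(=O)(OCC)OCC)CCC | intermediate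
36 | protected macrocycle: target with the C22/C23 diol as acetonide and C25-OH as TBS ether | CCC[C@@H]1OC(=O)/C(C)=C/[C@H](C)CCCCCCCC[C@@H](CC)/C=C/C=C(\COC)CC[C@H]2OC(C)(C)O[C@H]2C[C@H](O[Si](C)(C)C(C)(C)C)CNC1=O | intermediate
37 | CNP0215906.3 | CCC[C@@H]1OC(=O)/C(C)=C/[C@H](C)CCCCCCCC[C@@H](CC)/C=C/C=C(\COC)CC[C@@H](O)[C@@H](O)C[C@H](O)CNC1=O | target

## Step count and risks

Total step count: 26.
Longest linear sequence: 14 steps (from 1 to 37 through steps 1–5, 8, 9, 11–13, 23–26).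

Step 9 (cross-metathesis of an internal alkene with an allylic branch) may be slow or incomplete. Fallback: set out from 13; ozonolysis of the propenyl group (O3, CH2Cl2/MeOH, −78 °C; PPh3) gives (2R,11R)-2-ethyl-11-methyl-12-[(triethylsilyl)oxy]dodecanal F1, and Wittig two-carbon homologation with Ph3P=CHCHO (toluene, 80 °C) comes back to the route at 14.

Step 23 (B-alkyl Suzuki–Miyaura coupling of a hindered bromodiene next to a base-sensitive phosphonate ester) may give low conversion or ester cleavage. Fallback: set out from 32; hydroboration–oxidation (9-BBN; NaBO3·4H2O) gives the 2-hydroxyethyl analogue of 32 F2, I2/PPh3/imidazole gives the 2-iodoethyl analogue of 32 F3, zinc insertion (Zn dust, LiCl, THF, 40 °C) gives the alkylzinc iodide of 32 F4, and Negishi coupling of this reagent with 19 (Pd(OAc)2, SPhos, THF/NMP, rt) comes back to the route at 34.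

Step 25 (28-membered macro-olefination) may give oligomers or E/Z mixtures. Fallback, which moves the ring closure to the C19–C20 bond: set out from 19 and 32; Swern oxidation of 19 as in step 24 gives (2R,11R,12E,14E)-15-bromo-11-ethyl-16-methoxy-2-methylhexadeca-12,14-dienal F5, intermolecular Horner–Wadsworth–Emmons reaction with 32 (LiCl, i-Pr2NEt, MeCN) gives the open-chain (2E)-enoate of 32 F6, 9-BBN hydroborates only its terminal vinyl group to give the B-alkyl-9-BBN of the open-chain enoate F7, and intramolecular B-alkyl Suzuki–Miyaura coupling (Pd(dppf)Cl2, AsPh3, K3PO4 aq., DMF/THF, 0.002 M) comes back to the route at 36.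

## Further compounds

F1 | step 9 | (2R,11R)-2-ethyl-11-methyl-12-[(triethylsilyl)oxy]dodecanal | CC[Si](CC)(CC)OC[C@H](C)CCCCCCCC[C@@H](CC)C=O
F2 | step 23 | (2S)-1-({(2S)-2-[(tert-butyldimethylsilyl)oxy]-3-[(4S,5R)-5-(2-hydroxyethyl)-2,2-dimethyl-1,3-dioxolan-4-yl]propyl}amino)-1-oxopentan-2-yl 2-(diethoxyphosphoryl)propanoate | OCC[C@H]1OC(C)(C)O[C@H]1C[C@H](O[Si](C)(C)C(C)(C)C)CNC(=O)[C@@H](OC(=O)C(C)P(=O)(OCC)OCC)CCC
F3 | step 23 | (2S)-1-({(2S)-2-[(tert-butyldimethylsilyl)oxy]-3-[(4S,5R)-5-(2-iodoethyl)-2,2-dimethyl-1,3-dioxolan-4-yl]propyl}amino)-1-oxopentan-2-yl 2-(diethoxyphosphoryl)propanoate | ICC[C@H]1OC(C)(C)O[C@H]1C[C@H](O[Si](C)(C)C(C)(C)C)CNC(=O)[C@@H](OC(=O)C(C)P(=O)(OCC)OCC)CCC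
F4 | step 23 | alkylzinc iodide formed from F3 by zinc insertion into the C–I bond | I[Zn]CC[C@H]1OC(C)(C)O[C@H]1C[C@H](O[Si](C)(C)C(C)(C)C)CNC(=O)[C@@H](OC(=O)C(C)P(=O)(OCC)OCC)CCC
F5 | step 25 | (2R,11R,12E,14E)-15-bromo-11-ethyl-16-methoxy-2-methylhexadeca-12,14-dienal | O=C[C@H](C)CCCCCCCC[C@@H](CC)/C=C/C=C(\COC)Br
F6 | step 25 | (2S)-1-({(2S)-2-[(tert-butyldimethylsilyl)oxy]-3-[(4S,5R)-2,2-dimethyl-5-vinyl-1,3-dioxolan-4-yl]propyl}amino)-1-oxopentan-2-yl (2E,4R,13R,14E,16E)-17-bromo-13-ethyl-18-methoxy-2,4-dimethyloctadeca-2,14,16-trienoate | C=C[C@H]1OC(C)(C)O[C@H]1C[C@H](O[Si](C)(C)C(C)(C)C)CNC(=O)[C@@H](OC(=O)/C(C)=C/[C@H](C)CCCCCCCC[C@@H](CC)/C=C/C=C(\COC)Br)CCC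
F7 | step 25 | B-alkyl-9-BBN from hydroboration of the terminal vinyl group of F6 (boron on C20) | C1CCC2CCCC1B2CC[C@H]1OC(C)(C)O[C@H]1C[C@H](O[Si](C)(C)C(C)(C)C)CNC(=O)[C@@H](OC(=O)/C(C)=C/[C@H](C)CCCCCCCC[C@@H](CC)/C=C/C=C(\COC)Br)CCC
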